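Readings and results come from a simulation with constants of no real substance; the scatter is artificial.

A small charge of gas, 3.0 mM held, is less than the 0.050 M of substrate, and I choose to treat the fall of substrate in this flask as pseudo-first-order, although none of the gas is in solution at the start.

- Thursday's: substrate 0.050 M; gas 3 mM (held); the very flask that is asked about, followed so far
- flask: substrate 0.050 M; gas 3.0 mM (held); time 4.0 d

Thursday's run (percent of the substrate charged): time / h: target / % = 10.0: 30; 12.0: 36; 20.0: 46; 25.0: 46; 30.0: 52; 50.0: 51

(standard deviation of a reading: 2 percentage points)

- when, up to 4.0 d, the flask holds most target
- the amount of target, in percent of the substrate charged, at that time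

- at the start none of the gas is in solution
- a reading or a percentage of target counts all its forms, free or not

If I read Thursday's first reading as all the substrate reacted so far, I get 28.0 h, the time in which substrate falls by a factor e: the substrate lifetime. By 50.0 h that lifetime reckons 83.2% of the substrate consumed, yet target reads 51%, so my reckoning leaves a gap of 32 percentage points, against 14 points at 30.0 h. The later gap is larger than the earlier one, while those two readings agree within their scatter, so I read the stall as a balance, with target leaking away as it is made. The gap's growth, set against a mean target of 51.5%, gives a loss life of 55.7 h. On this reckoning target peaks where substrate left over its lifetime equals target over its loss life, which comes at 1.58 d.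

The weak link is that difference of two gaps, each carrying the 2 points scatter. Reforged, the whole gap at 50.0 h over the mean of all the readings gives 67.6 h and a peak at 1.80 d. I commit to a time in that span, earlier than the forecast, and to an amount near that mean of 51.5%. The forecast says 2.5 d and 53%, expecting a flat top “with the time poorly determined”.

The flask gives 1.51 d and 50.7%.

    substrate + partner ⇌ target (K = 810 M⁻¹, k = 0.00650 M⁻¹ s⁻¹)
    gas ⇌ partner, rate k2*(csat - [partner]) (kL = 5.90 × 10⁻⁴ s⁻¹)
    target → over-reaction product (k = 6.40 × 10⁻⁶ s⁻¹)
    crystals ⇌ target, rate k4*(cs4 - [target]) while solid is left; crystals form when [target] > cs4 (solubility = 16.0 mM, k = 1.40 × 10⁻⁴ s⁻¹)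

At that time the lifetime reckons 27.4% of substrate left in the flask, which holds 25.3%. In the neighbouring flask, charged with 0.085 M of substrate under the same gas, the same lifetime reckons 3.24% left at 4.0 d. That neighbouring flask holds more substrate than reckoned, 7.92% of its charge, and its best target is 62.1%.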